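## Structural features

The target 25 is an achiral triaryl: a hexasubstituted benzene core whose C2, C3, C5 and C6 carry methoxy groups and whose C1 and C4 are bonded to C3 of two indoles, one unsubstituted and one bearing a 3-methylbut-2-enyl (prenyl) chain at C5. It has no stereocentre, so no neighbouring stereocentres have to be related; the only stereocentre of the route is a transient carbinol carbon (the future C3 of the unsubstituted indole), carried as a racemate and erased by dehydration. The fragile groups are the trisubstituted prenyl alkene (acid, electrophilic halogen, hydrogenation), the tetramethoxybenzene core, which is oxidised very easily to a quinone, and the two indoles with free N–H and nucleophilic C2. The real difficulty is twofold: each core–indole bond is flanked by two ortho methoxy groups and is a hindered biaryl bond, and the symmetrical core must receive two different indoles. The benzo ring of the unsubstituted indole (C3a, C4, C5, C6, C7, C7a) carries hydrogen on four adjacent carbons, C4 to C7. The key step uses this: the ring is divided into three two-carbon units, C7a–C7 (an ethynyl group on N1), C3a–C4 (an ethynyl group on C3) and C5–C6 (acetylene), with N1–C2–C3 as the tether, so the benzene ring and the five-membered ring form together. As a consequence the second hindered aryl–indole bond is made as an aryl–carbonyl bond by acylation of an aryllithium, and the indole is reached at the alcohol oxidation level, so no oxidant meets the electron-rich core.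

## Logic of the disconnections

25 to 23: the two N–H bonds are traced back to an N–S bond (unsubstituted indole) and an N–Si bond (prenylated indole). The sulfonyl group is what an ynamide needs, and the bulky silyl group is what the organolithium and borylation chemistry needs. Nothing is gained in skeleton, but the forward step must cleave both groups in one operation without acid, reductant or oxidant.

23 to 21: the C2=C3 double bond is replaced by C3–OH and C2–H. This puts C3 at the oxidation level that an acetylide addition to a ketone delivers and turns the aromatic heterocycle into a saturated tether. The forward dehydration must be mild; its regiochemistry is unambiguous because only C2 carries β-hydrogens.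

21 to 19 and 20: C3a–C7a, C4–C5 and C6–C7 are cut. Two rings disappear and the product reduces to an acyclic diyne on the core plus a two-carbon gas. The forward step must favour cross-trimerisation over self-coupling of 19 and must tolerate a free tertiary alcohol, a prenyl alkene and an N-silyl indole.

19 to 17 and 18: the N1–C7a bond (nitrogen to alkyne carbon) is cut. The terminal ynamide is the most sensitive function of the route, so it is introduced last; what remains is a robust sulfonamide N–H. The forward step must ethynylate nitrogen selectively beside a tertiary hydroxyl and a terminal alkyne, and without fluoride, which would remove the N-silyl group.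

17 to 15 and 16: the C3–C3a bond is cut, which removes the stereocentre and one alkyne and leaves a ketone. The forward addition must reach a carbonyl shielded by two ortho methoxy groups and must not enolise it.

15 to 9 and 12: the aryl–carbonyl bond is cut. This replaces a second hindered biaryl coupling by acylation of an aryllithium and separates the core–prenylindole unit from a two-carbon glycine unit. The forward step needs a clean bromine–lithium exchange beside the N-silyl indole and the prenyl group, and the acidic N–H of 12 must be dealt with beforehand.

12 to 10: the amide C–N bond is cut, giving a commercial amino-acid derivative. The forward step is a routine amide coupling.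

9 to 6 and 8: the core–indole C3 bond is cut; it is the only true biaryl coupling of the plan and it desymmetrises the core. The forward coupling must be mono-selective on a symmetrical, di-ortho-substituted dibromide.

8 to 7: two C–Br bonds are cut. The two free positions of 7 are the only C–H sites and are activated, so the forward bromination has no selectivity problem.

6 to 5: the C3–B bond is cut back to C3–H. The forward borylation must choose C3 over all other ring positions and spare the alkene.

5 to 2 and 3: the C5–CH2 bond is cut. The forward alkylation must occur at the primary carbon of 3 and not at its fully substituted end.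

2 to 1: the N–Si bond is cut, giving a commercial bromoindole.

## Other disconnections considered

Alternative 1: The cut is N1–C2 and C3–C3a of the prenylated indole (and, one stage earlier, the same bonds of the other indole). In the forward direction, Pd(OAc)2-catalysed Larock heteroannulation of 2-iodo-4-(3-methylbut-2-enyl)aniline A2 with the silyl alkyne 3-[2,3,5,6-tetramethoxy-4-(trimethylsilylethynyl)phenyl]-2-(trimethylsilyl)indole A3 would give the bis(2-trimethylsilyl) compound A1, and protodesilylation would give the target.
- In favour: both indoles come from one symmetrical bis-alkyne that 8 would deliver in a single Sonogashira step, and no hindered biaryl coupling is needed. At roughly seven steps it is better than the chosen plan on step economy.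
- Against: regiocontrol relies on the silyl group being the larger alkyne substituent, but the other substituent is a di-ortho-methoxyaryl group of comparable bulk, so the sense of carbopalladation is not secure. A2 requires electrophilic iodination beside a prenyl alkene. Removing two C2 silyl groups calls for acid or hot fluoride, and acid is what the prenyl group tolerates least.
- Comparison: the first annulation on the symmetrical bis-alkyne is statistical, which is equal to the statistical mono-coupling of step 5. Mechanistically it is carbopalladation and C–N reductive elimination near 100 °C, against a rhodium cycle at room temperature with no regiochemical question.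

Alternative 2: The cut is the two C–C bonds of the central ring that join each indole-bearing carbon to the neighbouring carbonyl carbon, which leads to two indol-3-ylpyruvate units held on catechol. In the forward direction, LiN(SiMe3)2 would convert the mixed catechol diester A5 into its bis-enolate. Two crossed Claisen condensations, the first across the template and the second a six-membered ring closure, would give the dihydroxyquinone A4. Reduction, fourfold O-methylation and removal of both N-protecting groups would follow.
- In favour: it mirrors the biosynthesis and creates the hexasubstituted core with both hindered aryl bonds already in place. On this structural point it is better than the chosen plan, which needs one hindered cross-coupling and one hindered ketone addition. The template enforces the mixed dimer.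
- Against: aldol attack on the more electrophilic ketone carbonyl can compete with Claisen attack on the aryl ester. Aryl esters can transacylate between molecules and scramble to symmetrical products. Enolisable indolylpyruvic acids are hard to load onto catechol one at a time. The tetrahydroxybenzene stage is air-sensitive, and removal of the 2-(trimethylsilyl)ethoxymethyl groups is harsh.
- Comparison: it closes the central ring (two C–C bonds, one ring) by anionic chemistry, whereas the chosen plan closes a peripheral benzene and a five-membered ring (three C–C bonds, two rings) by catalysis. Step counts are about equal. The precedent for the templated double condensation is weaker than for the cyclotrimerisation.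

Alternative 3: The cut is C3a–C7a and C4–C5 of the prenylated indole, which leads to a 2-aminofuran carrying the prenyl group at its C5 and a vinyl carbinol tether on nitrogen. In the forward direction, heating the carbamate A7 near 180 °C would bring about an intramolecular Diels–Alder reaction of the furan with the vinyl group. Opening of the oxygen bridge, loss of two molecules of water and thermal loss of the tert-butoxycarbonyl group would give A6, and Bu4NF would then give the target.
- In favour: it is metal-free and needs neither acetylene gas nor a terminal ynamide. The other indole would come from a commercial boronate, so no prenylindole boronate has to be made. On these points it is better than the chosen plan.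
- Against: 180 °C with a tertiary benzylic and allylic alcohol and a prenyl group invites ionisation, allylic transposition and ene processes. The dienophile is unactivated. The carbamate must not lose its tert-butoxycarbonyl group before the cycloaddition, because free 2-aminofurans decompose. The tertiary alcohol left at C5 after bridge opening can dehydrate toward the prenyl chain.
- Comparison: the logic is equal to the chosen plan (an indole built on the preformed core through a C3 carbinol and aromatised by dehydration, with no oxidant). Preparing A7 needs the same hindered ketone addition plus a difficult N-alkylation, so step economy is about equal. The chosen key step runs at room temperature.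

Key step: step 10

Remarks on the chemistry and assumptions:
- Compounds 17, 19, 21 and 22 are racemates; their single stereocentre is destroyed in step 11 and the target is achiral.
- Atom bookkeeping of the key step was checked: the ynamide alkyne supplies C7a and C7, the alkyne on the carbinol carbon supplies C3a and C4, and acetylene supplies C5 and C6. The new bonds are C3a–C7a, C4–C5 and C6–C7. The structures of 19 and 21 agree with this and with the target, so no structural correction is needed.
- Three design choices protect the precursor. The sulfonamide N–H is kept through both organometallic additions. The terminal ynamide is installed last and directly in its unsilylated form, so no fluoride touches the N-silyl indole. 19 is purified on triethylamine-deactivated silica and used at once.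
- Building blocks whose atoms reach the target carry numbers; auxiliary reagents that transfer atoms are given by name and SMILES on the reagents line.

## Route

Step 1
Reactants: 1 5-bromoindole
Product: 2 5-bromo-1-(triisopropylsilyl)indole
Conditions: NaH, THF, 0 °C; i-Pr3SiCl, rt
Reagents that add atoms: triisopropylsilyl chloride, CC(C)[Si](Cl)(C(C)C)C(C)C
Why: N-silylation of the sodium indolide; the bulky silyl group survives organolithium reagents and shields C2 and C7 in steps 2, 3 and 7.

Step 2
Reactants: 2 5-bromo-1-(triisopropylsilyl)indole; 3 3-methylbut-2-enyl bromide (prenyl bromide)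
Product: 5 5-(3-methylbut-2-enyl)-1-(triisopropylsilyl)indole, via aryllithium 4 (not isolated)
Conditions: t-BuLi (2 equiv), THF, −78 °C; then 3, −78 °C → rt
Reagents that add atoms: 3-methylbut-2-enyl bromide (3), CC(C)=CCBr
Why: Bromine–lithium exchange (the second equivalent of t-BuLi destroys t-BuBr) followed by SN2 alkylation of the aryllithium at the primary carbon of 3; attack at the fully substituted allylic terminus is sterically disfavoured, and the N-silyl group prevents C2 deprotonation.

Step 3
Reactants: 5 5-(3-methylbut-2-enyl)-1-(triisopropylsilyl)indole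
Product: 6 5-(3-methylbut-2-enyl)-3-(4,4,5,5-tetramethyl-1,3,2-dioxaborolan-2-yl)-1-(triisopropylsilyl)indole
Conditions: [Ir(OMe)(cod)]2 (1.5 mol %), 4,4′-di-tert-butyl-2,2′-bipyridine (3 mol %), B2pin2 (1 equiv), hexane, 60 °C
Reagents that add atoms: bis(pinacolato)diboron, CC1(C)OB(OC1(C)C)B1OC(C)(C)C(C)(C)O1
Why: Iridium-catalysed aromatic C–H borylation by a trivalent iridium tris(boryl) complex is sterically controlled: C2 and C7 are shielded by the N-silyl group and C4 and C6 lie ortho to the prenyl chain, so C3 should react, while the trisubstituted alkene is a poor substrate for hydroboration.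

Step 4
Reactants: 7 1,2,4,5-tetramethoxybenzene
Product: 8 1,4-dibromo-2,3,5,6-tetramethoxybenzene
Conditions: Br2 (2.1 equiv), CH2Cl2, 0 °C → rt
Reagents that add atoms: bromine, BrBr
Why: Electrophilic aromatic bromination; the two free positions are the only C–H sites and each is activated by two ortho methoxy groups, so dibromination is unambiguous.

Step 5
Reactants: 6 5-(3-methylbut-2-enyl)-3-(4,4,5,5-tetramethyl-1,3,2-dioxaborolan-2-yl)-1-(triisopropylsilyl)indole; 8 1,4-dibromo-2,3,5,6-tetramethoxybenzene (threefold excess)
Product: 9 3-(4-bromo-2,3,5,6-tetramethoxyphenyl)-5-(3-methylbut-2-enyl)-1-(triisopropylsilyl)indole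
Conditions: Pd(OAc)2 (5 mol %), SPhos (10 mol %), K3PO4, toluene–H2O (10:1), 90 °C
Reagents that add atoms: none
Why: Suzuki–Miyaura coupling; the bulky electron-rich phosphine lets zerovalent palladium insert into the di-ortho-substituted C–Br bond, and the excess of symmetrical, recoverable 8 together with the greater hindrance of the mono-coupled bromide should keep double coupling low.

Step 6
Reactants: 10 N-tosylglycine
Product: 12 N-methoxy-N-methyl-2-(4-methylphenylsulfonylamino)acetamide, via acyl imidazole 11 (not isolated)
Conditions: CDI, THF, rt; then MeNHOMe·HCl, rt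
Reagents that add atoms: N,O-dimethylhydroxylamine hydrochloride, CNOC.Cl
Why: Amide coupling through the acyl imidazole to give the Weinreb amide; the sulfonamide N–H is too weakly nucleophilic to compete with the hydroxylamine.

Step 7
Reactants: 9 3-(4-bromo-2,3,5,6-tetramethoxyphenyl)-5-(3-methylbut-2-enyl)-1-(triisopropylsilyl)indole; 12 N-methoxy-N-methyl-2-(4-methylphenylsulfonylamino)acetamide
Product: 15 4-methyl-N-{2-oxo-2-[2,3,5,6-tetramethoxy-4-(5-prenyl-1-triisopropylsilylindol-3-yl)phenyl]ethyl}benzenesulfonamide, via aryllithium 13 (not isolated), via N-chloromagnesio amide 14 (not isolated)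
Conditions: 9: n-BuLi, THF, −78 °C; 12: i-PrMgCl (1 equiv), THF, −20 °C; combine, −78 → 0 °C; aq. NH4Cl
Reagents that add atoms: none
Why: Weinreb ketone synthesis: fast bromine–lithium exchange gives an aryllithium stabilised by the flanking methoxy groups, prior N-deprotonation of 12 stops the acidic N–H from quenching it and disfavours α-deprotonation, and the chelated tetrahedral adduct releases the ketone only on work-up, so over-addition is excluded.

Step 8
Reactants: 15 4-methyl-N-{2-oxo-2-[2,3,5,6-tetramethoxy-4-(5-prenyl-1-triisopropylsilylindol-3-yl)phenyl]ethyl}benzenesulfonamide; 16 ethynylmagnesium bromide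
Product: 17 racemic N-{2-hydroxy-2-[2,3,5,6-tetramethoxy-4-(5-prenyl-1-triisopropylsilylindol-3-yl)phenyl]but-3-ynyl}-4-methylbenzenesulfonamide
Conditions: HC≡CMgBr (4 equiv), LaCl3·2LiCl (1 equiv), THF, 0 °C → rt; aq. NH4Cl
Reagents that add atoms: ethynylmagnesium bromide (16), C#C[Mg]Br
Why: Grignard (acetylide) addition to the ketone: the first equivalent deprotonates the sulfonamide, which suppresses enolisation, and the lanthanum salt activates the shielded carbonyl toward the small linear nucleophile; the carbinol centre forms without facial bias, giving a racemate that is irrelevant because step 11 removes the centre.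

Step 9
Reactants: 17 racemic N-{2-hydroxy-2-[2,3,5,6-tetramethoxy-4-(5-prenyl-1-triisopropylsilylindol-3-yl)phenyl]but-3-ynyl}-4-methylbenzenesulfonamide; 18 1-[(trimethylsilyl)ethynyl]-1,2-benziodoxol-3(1H)-one (TMS-EBX)
Product: 19 racemic N-ethynyl-N-{2-hydroxy-2-[2,3,5,6-tetramethoxy-4-(5-prenyl-1-triisopropylsilylindol-3-yl)phenyl]but-3-ynyl}-4-methylbenzenesulfonamide
Conditions: 18 (1.3 equiv), K2CO3, EtOH–THF, rt
Reagents that add atoms: TMS-EBX (18), C[Si](C)(C)C#CI1OC(=O)c2ccccc12
Why: N-ethynylation of a sulfonamide with an ethynylbenziodoxolone: carbonate in ethanol desilylates 18 and deprotonates only the sulfonamide (far more acidic than the tertiary alcohol), the N-anion adds to the β-carbon of the trivalent-iodine alkyne, 2-iodobenzoate leaves, and a 1,2-hydrogen shift of the alkylidene carbene gives the terminal ynamide directly, so no fluoride is needed and the N-silyl indole stays intact.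

Step 10
Reactants: 19 racemic N-ethynyl-N-{2-hydroxy-2-[2,3,5,6-tetramethoxy-4-(5-prenyl-1-triisopropylsilylindol-3-yl)phenyl]but-3-ynyl}-4-methylbenzenesulfonamide; 20 acetylene
Product: 21 racemic 3-[2,3,5,6-tetramethoxy-4-(5-prenyl-1-triisopropylsilylindol-3-yl)phenyl]-1-tosylindolin-3-ol
Conditions: RhCl(PPh3)3 (10 mol %), HC≡CH (1 atm), toluene, rt, slow addition of 19 at high dilution
Reagents that add atoms: acetylene (20), C#C
Why: The closest known reaction type is the RhCl(PPh3)3-catalysed [2+2+2] cross-cyclotrimerisation of N-sulfonyl ynamide-tethered 1,6-diynes with acetylene to give indolines. Monovalent rhodium binds both alkynes of 19 and undergoes oxidative cyclisation to a trivalent rhodacyclopentadiene, which forms C3a–C7a and closes the five-membered ring (N1, C2, C3, C3a, C7a) by metallacycle annulation across the three-atom tether. Acetylene then coordinates and inserts into a Rh–C bond, and reductive elimination forms C4–C5 and C6–C7, closes the benzene ring and returns monovalent rhodium. No stereocentre is created; the carbinol carbon set in step 8 is carried through as the racemate. The selectivity needed is cross-trimerisation over self-coupling of the diyne, and it is secured by the short tether and the quaternary C3 (gem-disubstitution favours the intramolecular oxidative cyclisation), by both alkynes being terminal, and by a large excess of acetylene with slow addition of 19. Acetylene is symmetrical, so no regiochemical question arises. The trisubstituted prenyl alkene is too hindered to insert, and the free tertiary hydroxyl, the N-silyl indole and the methoxy groups are inert to the neutral catalyst at room temperature.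

Step 11
Reactants: 21 racemic 3-[2,3,5,6-tetramethoxy-4-(5-prenyl-1-triisopropylsilylindol-3-yl)phenyl]-1-tosylindolin-3-ol
Product: 23 3-[2,3,5,6-tetramethoxy-4-(5-prenyl-1-triisopropylsilylindol-3-yl)phenyl]-1-(4-methylphenylsulfonyl)indole, via tertiary mesylate 22 (not isolated)
Conditions: MsCl, Et3N, DMAP (cat.), CH2Cl2, 0 °C → rt
Reagents that add atoms: none
Why: Sulfonylation of the tertiary benzylic alcohol (through sulfene) gives a mesylate that ionises and loses a proton from C2, the only carbon with β-hydrogens (E1 dehydration driven by aromatisation); the basic, non-oxidising medium spares the prenyl alkene, the N-silyl group and the electron-rich core.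

Step 12
Reactants: 23 3-[2,3,5,6-tetramethoxy-4-(5-prenyl-1-triisopropylsilylindol-3-yl)phenyl]-1-(4-methylphenylsulfonyl)indole
Product: 25 3-[4-(1H-indol-3-yl)-2,3,5,6-tetramethoxyphenyl]-5-(3-methylbut-2-enyl)-1H-indole, via desilylated N-tosyl indole 24 (not isolated)
Conditions: Bu4NF (5 equiv), THF, 65 °C
Reagents that add atoms: none
Why: Fluoride cleaves the N–Si bond at once and, on heating, attacks sulfur of the N-sulfonylindole, whose indolide is a good leaving group (fluoride-mediated N-desulfonylation), so both protecting groups fall in one non-acidic, non-reducing operation that leaves the prenyl and methoxy groups untouched.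

## Compound list

1 | 5-bromoindole | Brc1ccc2[nH]ccc2c1 | starting material
2 | 5-bromo-1-(triisopropylsilyl)indole | CC(C)[Si](C(C)C)(C(C)C)n1ccc2cc(Br)ccc12 | intermediate
3 | 3-methylbut-2-enyl bromide (prenyl bromide) | CC(C)=CCBr | starting material
4 | 5-lithio-1-(triisopropylsilyl)indole | CC(C)[Si](C(C)C)(C(C)C)n1ccc2cc([Li])ccc12 | intermediate (not isolated)
5 | 5-(3-methylbut-2-enyl)-1-(triisopropylsilyl)indole | CC(C)=CCc1ccc2c(ccn2[Si](C(C)C)(C(C)C)C(C)C)c1 | intermediate
6 | 5-(3-methylbut-2-enyl)-3-(4,4,5,5-tetramethyl-1,3,2-dioxaborolan-2-yl)-1-(triisopropylsilyl)indole | CC(C)=CCc1ccc2c(c1)c(B1OC(C)(C)C(C)(C)O1)cn2[Si](C(C)C)(C(C)C)C(C)C | intermediate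
7 | 1,2,4,5-tetramethoxybenzene | COc1cc(OC)c(OC)cc1OC | starting material
8 | 1,4-dibromo-2,3,5,6-tetramethoxybenzene | COc1c(OC)c(Br)c(OC)c(OC)c1Br | intermediate
9 | 3-(4-bromo-2,3,5,6-tetramethoxyphenyl)-5-(3-methylbut-2-enyl)-1-(triisopropylsilyl)indole | COc1c(OC)c(-c2cn([Si](C(C)C)(C(C)C)C(C)C)c3ccc(CC=C(C)C)cc23)c(OC)c(OC)c1Br | intermediate
10 | N-tosylglycine | Cc1ccc(cc1)S(=O)(=O)NCC(O)=O | starting material
11 | 1-[N-(4-methylphenylsulfonyl)glycyl]imidazole | Cc1ccc(cc1)S(=O)(=O)NCC(=O)n1ccnc1 | intermediate (not isolated)
12 | N-methoxy-N-methyl-2-(4-methylphenylsulfonylamino)acetamide | CON(C)C(=O)CNS(=O)(=O)c1ccc(C)cc1 | intermediate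
13 | [2,3,5,6-tetramethoxy-4-(5-prenyl-1-triisopropylsilylindol-3-yl)phenyl]lithium | COc1c(OC)c(-c2cn([Si](C(C)C)(C(C)C)C(C)C)c3ccc(CC=C(C)C)cc23)c(OC)c(OC)c1[Li] | intermediate (not isolated)
14 | N-chloromagnesio derivative of 12 | CON(C)C(=O)CN([Mg]Cl)S(=O)(=O)c1ccc(C)cc1 | intermediate (not isolated)
15 | 4-methyl-N-{2-oxo-2-[2,3,5,6-tetramethoxy-4-(5-prenyl-1-triisopropylsilylindol-3-yl)phenyl]ethyl}benzenesulfonamide | COc1c(OC)c(-c2cn([Si](C(C)C)(C(C)C)C(C)C)c3ccc(CC=C(C)C)cc23)c(OC)c(OC)c1C(=O)CNS(=O)(=O)c1ccc(C)cc1 | intermediate
16 | ethynylmagnesium bromide | C#C[Mg]Br | starting material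
17 | racemic N-{2-hydroxy-2-[2,3,5,6-tetramethoxy-4-(5-prenyl-1-triisopropylsilylindol-3-yl)phenyl]but-3-ynyl}-4-methylbenzenesulfonamide | C#CC(O)(CNS(=O)(=O)c1ccc(C)cc1)c1c(OC)c(OC)c(-c2cn([Si](C(C)C)(C(C)C)C(C)C)c3ccc(CC=C(C)C)cc23)c(OC)c1OC | intermediate
18 | 1-[(trimethylsilyl)ethynyl]-1,2-benziodoxol-3(1H)-one (TMS-EBX) | C[Si](C)(C)C#CI1OC(=O)c2ccccc12 | starting material
19 | racemic N-ethynyl-N-{2-hydroxy-2-[2,3,5,6-tetramethoxy-4-(5-prenyl-1-triisopropylsilylindol-3-yl)phenyl]but-3-ynyl}-4-methylbenzenesulfonamide | C#CN(CC(O)(C#C)c1c(OC)c(OC)c(-c2cn([Si](C(C)C)(C(C)C)C(C)C)c3ccc(CC=C(C)C)cc23)c(OC)c1OC)S(=O)(=O)c1ccc(C)cc1 | intermediate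
20 | acetylene | C#C | starting material
21 | racemic 3-[2,3,5,6-tetramethoxy-4-(5-prenyl-1-triisopropylsilylindol-3-yl)phenyl]-1-tosylindolin-3-ol | OC1(CN(S(=O)(=O)c2ccc(C)cc2)c2ccccc12)c1c(OC)c(OC)c(-c2cn([Si](C(C)C)(C(C)C)C(C)C)c3ccc(CC=C(C)C)cc23)c(OC)c1OC | intermediate
22 | racemic methanesulfonate of 21 | CS(=O)(=O)OC1(CN(S(=O)(=O)c2ccc(C)cc2)c2ccccc12)c1c(OC)c(OC)c(-c2cn([Si](C(C)C)(C(C)C)C(C)C)c3ccc(CC=C(C)C)cc23)c(OC)c1OC | intermediate (not isolated)
23 | 3-[2,3,5,6-tetramethoxy-4-(5-prenyl-1-triisopropylsilylindol-3-yl)phenyl]-1-(4-methylphenylsulfonyl)indole | COc1c(OC)c(-c2cn([Si](C(C)C)(C(C)C)C(C)C)c3ccc(CC=C(C)C)cc23)c(OC)c(OC)c1-c1cn(S(=O)(=O)c2ccc(C)cc2)c2ccccc12 | intermediate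
24 | 3-[2,3,5,6-tetramethoxy-4-(5-prenyl-1H-indol-3-yl)phenyl]-1-(4-methylphenylsulfonyl)indole | COc1c(OC)c(-c2c[nH]c3ccc(CC=C(C)C)cc23)c(OC)c(OC)c1-c1cn(S(=O)(=O)c2ccc(C)cc2)c2ccccc12 | intermediate (not isolated)
25 | 3-[4-(1H-indol-3-yl)-2,3,5,6-tetramethoxyphenyl]-5-(3-methylbut-2-enyl)-1H-indole | COc1c(OC)c(-c2c[nH]c3ccc(CC=C(C)C)cc23)c(OC)c(OC)c1-c1c[nH]c2ccccc12 | target

## Step count and least certain steps

Total: 12 steps. Longest linear sequence: 10 steps (steps 1, 2, 3, 5, 7, 8, 9, 10, 11, 12, from 5-bromoindole); steps 4 and 6 are side branches.

**Step 10 (key step).** The most likely failure is self-coupling of the diyne through its rhodacycle, or sluggish oxidative cyclisation because the alkyne on C3 sits beside a quaternary carbon bearing a di-ortho-substituted aryl group. Acid-induced hydration of the terminal ynamide before it reacts would be a further loss. The fallback sets out from 9 and returns at 25; it gives up the ring construction and attaches the indole ready-made. Suzuki–Miyaura coupling of 9 with commercial 1-(triisopropylsilyl)indol-3-ylboronic acid pinacol ester (Pd(OAc)2, SPhos, K3PO4, toluene–H2O, 100 °C) should give 3-{2,3,5,6-tetramethoxy-4-[1-(triisopropylsilyl)indol-3-yl]phenyl}-5-(3-methylbut-2-enyl)-1-(triisopropylsilyl)indole F1. Bu4NF in THF then removes both silyl groups to give 25.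

**Step 9.** The most likely failure is participation of the neighbouring tertiary hydroxyl (addition across the newly formed ynamide, or interception of the iodine reagent), or slow N-alkynylation because the nitrogen sits next to a quaternary carbon. The fallback sets out from 15 and returns at 19; it reverses the order so that no hydroxyl is present during alkynylation. 15 is ethynylated with 18 and K2CO3 in EtOH–THF to give N-ethynyl-4-methyl-N-{2-oxo-2-[2,3,5,6-tetramethoxy-4-(5-prenyl-1-triisopropylsilylindol-3-yl)phenyl]ethyl}benzenesulfonamide F2. Non-basic acetylide addition to its ketone (lithium acetylide with CeCl3, THF, −78 °C) then gives 19.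

**Step 8.** The most likely failure is lack of addition, because the ortho methoxy groups of the twisted aryl ketone shield both faces of the carbonyl, with deprotonation taking over. The fallback sets out from 12 and 9 and returns at 17; it forms the hindered bond from the aryl side. 12 and LiC≡CSiMe3 (2.2 equiv, THF, −78 → 0 °C) give the ynone 4-methyl-N-[2-oxo-4-(trimethylsilyl)but-3-ynyl]benzenesulfonamide F3. F3 is N-lithiated with LiN(SiMe3)2 at −78 °C and treated with aryllithium 13 (from 9 and n-BuLi); 1,2-addition gives racemic N-{2-hydroxy-2-[2,3,5,6-tetramethoxy-4-(5-prenyl-1-triisopropylsilylindol-3-yl)phenyl]-4-(trimethylsilyl)but-3-ynyl}-4-methylbenzenesulfonamide F4. K2CO3 in MeOH cleaves the alkynyl C–Si bond to give 17.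

**Step 5.** The most likely failure is double coupling, or protodeboronation of 6 outrunning a slow oxidative addition into the hindered, electron-rich C–Br bond. The fallback sets out from 8 and returns at 9; it desymmetrises the electrophile. One bromine–lithium exchange on 8 (n-BuLi, 1 equiv, THF, −78 °C) and an I2 quench give 1-bromo-4-iodo-2,3,5,6-tetramethoxybenzene F5. Coupling with 6 (1 equiv; Pd(PPh3)4, K3PO4, dioxane–H2O, 70 °C) should occur selectively at the C–I bond and give 9.

**Step 3.** The most likely failure is hydroboration or isomerisation of the prenyl alkene by the HBpin formed under iridium catalysis, or incomplete regiocontrol. The fallback sets out from 5 and returns at 6; it uses electrophilic halogenation and metal exchange. NBS in THF at −78 °C brominates C3 to give 3-bromo-5-(3-methylbut-2-enyl)-1-(triisopropylsilyl)indole F6. t-BuLi (2 equiv, THF, −78 °C) followed by 2-isopropoxy-4,4,5,5-tetramethyl-1,3,2-dioxaborolane gives 6.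

## Further compounds

F1 | step 10 | 3-{2,3,5,6-tetramethoxy-4-[1-(triisopropylsilyl)indol-3-yl]phenyl}-5-(3-methylbut-2-enyl)-1-(triisopropylsilyl)indole | COc1c(OC)c(-c2cn([Si](C(C)C)(C(C)C)C(C)C)c3ccc(CC=C(C)C)cc23)c(OC)c(OC)c1-c1cn([Si](C(C)C)(C(C)C)C(C)C)c2ccccc12
F2 | step 9 | N-ethynyl-4-methyl-N-{2-oxo-2-[2,3,5,6-tetramethoxy-4-(5-prenyl-1-triisopropylsilylindol-3-yl)phenyl]ethyl}benzenesulfonamide | C#CN(CC(=O)c1c(OC)c(OC)c(-c2cn([Si](C(C)C)(C(C)C)C(C)C)c3ccc(CC=C(C)C)cc23)c(OC)c1OC)S(=O)(=O)c1ccc(C)cc1
F3 | step 8 | 4-methyl-N-[2-oxo-4-(trimethylsilyl)but-3-ynyl]benzenesulfonamide | C[Si](C)(C)C#CC(=O)CNS(=O)(=O)c1ccc(C)cc1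
F4 | step 8 | racemic N-{2-hydroxy-2-[2,3,5,6-tetramethoxy-4-(5-prenyl-1-triisopropylsilylindol-3-yl)phenyl]-4-(trimethylsilyl)but-3-ynyl}-4-methylbenzenesulfonamide | C[Si](C)(C)C#CC(O)(CNS(=O)(=O)c1ccc(C)cc1)c1c(OC)c(OC)c(-c2cn([Si](C(C)C)(C(C)C)C(C)C)c3ccc(CC=C(C)C)cc23)c(OC)c1OC
F5 | step 5 | 1-bromo-4-iodo-2,3,5,6-tetramethoxybenzene | COc1c(OC)c(I)c(OC)c(OC)c1Br
F6 | step 3 | 3-bromo-5-(3-methylbut-2-enyl)-1-(triisopropylsilyl)indole | CC(C)=CCc1ccc2c(c1)c(Br)cn2[Si](C(C)C)(C(C)C)C(C)C
A1 | alternative 1 | 3-{2,3,5,6-tetramethoxy-4-[2-(trimethylsilyl)-1H-indol-3-yl]phenyl}-5-(3-methylbut-2-enyl)-2-(trimethylsilyl)-1H-indole | COc1c(OC)c(-c2c([Si](C)(C)C)[nH]c3ccc(CC=C(C)C)cc23)c(OC)c(OC)c1-c1c([Si](C)(C)C)[nH]c2ccccc12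
A2 | alternative 1 | 2-iodo-4-(3-methylbut-2-enyl)aniline | CC(C)=CCc1ccc(N)c(I)c1
A3 | alternative 1 | 3-[2,3,5,6-tetramethoxy-4-(trimethylsilylethynyl)phenyl]-2-(trimethylsilyl)-1H-indole | COc1c(OC)c(C#C[Si](C)(C)C)c(OC)c(OC)c1-c1c([Si](C)(C)C)[nH]c2ccccc12
A4 | alternative 2 | 2,5-dihydroxy-3-{5-(3-methylbut-2-enyl)-1-[2-(trimethylsilyl)ethoxymethyl]indol-3-yl}-6-{1-[2-(trimethylsilyl)ethoxymethyl]indol-3-yl}-1,4-benzoquinone | O=C1C(O)=C(c2cn(COCC[Si](C)(C)C)c3ccc(CC=C(C)C)cc23)C(=O)C(O)=C1c1cn(COCC[Si](C)(C)C)c2ccccc12
A5 | alternative 2 | mixed catechol diester of the two N-[2-(trimethylsilyl)ethoxymethyl]-protected indol-3-ylpyruvic acids (5-prenylated and unsubstituted) | O=C(Cc1cn(COCC[Si](C)(C)C)c2ccc(CC=C(C)C)cc12)C(=O)Oc1ccccc1OC(=O)C(=O)Cc1cn(COCC[Si](C)(C)C)c2ccccc12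
A6 | alternative 3 | 3-{2,3,5,6-tetramethoxy-4-[1-(triisopropylsilyl)indol-3-yl]phenyl}-5-(3-methylbut-2-enyl)-1H-indole | COc1c(OC)c(-c2c[nH]c3ccc(CC=C(C)C)cc23)c(OC)c(OC)c1-c1cn([Si](C(C)C)(C(C)C)C(C)C)c2ccccc12
A7 | alternative 3 | racemic tert-butyl N-{2-hydroxy-2-[2,3,5,6-tetramethoxy-4-(1-triisopropylsilylindol-3-yl)phenyl]but-3-enyl}-N-[5-(3-methylbut-2-enyl)furan-2-yl]carbamate | CC(C)=CCc1ccc(o1)N(CC(O)(C=C)c1c(OC)c(OC)c(-c2cn([Si](C(C)C)(C(C)C)C(C)C)c3ccccc23)c(OC)c1OC)C(=O)OC(C)(C)C
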